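**Plan**

- Retrosynthesis: the two outer ring–CH2 bonds to the gem-dimethyl trione end units are cut first, then the twelve OH groups are returned to OCH3, then the four aryl–C(=O)propyl bonds of rings A to D are cut, and last the three inner CH2 bridges.
- Enabling feature: in each aromatic ring A to D the butyryl carbonyl sits on a ring carbon whose two ring neighbours both carry oxygen. A CH2-linked chain of four 1,3,5-trimethoxybenzene rings still has such a C–H on every ring (one on B and C, two equivalent ones on A and D).
- Forward: no ring is built; all six-membered rings are bought. The chain grows from the centre outwards (two-ring methane from formaldehyde, its dialdehyde, four-ring chain), is butyrylated four times in one operation, demethylated, aminomethylated at both ends, and capped with two butyrylfilicinic acid units made separately from phloroglucinol.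
- Stereochemistry: the target has no stereocentre; the two carbinol carbons that appear on the way are reduced to CH2.

Key step: step 5

Remark on the chemistry: the enol form written in the target SMILES is taken as the compound; all tautomers of the trione end units and of the acylphloroglucinol rings are treated as one substance.

**Route**

Step 1
Reactants: 1 1,3,5-trimethoxybenzene; 2 formaldehyde (used as paraformaldehyde)
Product: 4 bis(2,4,6-trimethoxyphenyl)methane, via 2,4,6-trimethoxybenzyl alcohol 3 (not isolated)
Conditions: 1 (6 equiv), (CH2O)n (1 equiv), H2SO4 (5 mol %), AcOH, 40 °C; excess 1 recovered by vacuum distillation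
Reagents that add atoms: none
Why: Acid-catalysed hydroxymethylation of 1 gives benzyl alcohol 3, whose stabilised benzyl cation alkylates a second molecule of 1 (Friedel–Crafts diarylmethane condensation), and the large excess of 1 should hold the reaction at the two-ring stage.

Step 2
Reactants: 4 bis(2,4,6-trimethoxyphenyl)methane
Product: 6 3,3'-methylenebis(2,4,6-trimethoxybenzaldehyde), via bis(iminium) dichloride 5 (not isolated)
Conditions: POCl3, DMF, 0 °C to 50 °C; then aq NaOH, rt
Reagents that add atoms: N,N-dimethylformamide, CN(C)C=O; water, O; phosphoryl chloride, O=P(Cl)(Cl)Cl (only the chloride counter-ions of intermediate 5)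
Why: Vilsmeier–Haack formylation: each ring offers a carbon between two methoxy groups, the iminium group deactivates its own ring against a second attack while the CH2-insulated other ring reacts independently, and the aprotic reagent spares the acid-labile bridge.

Step 3
Reactants: 6 3,3'-methylenebis(2,4,6-trimethoxybenzaldehyde); 1 1,3,5-trimethoxybenzene
Product: 8 bis-carbinol (each CHO of 6 turned into CH(OH)(2,4,6-trimethoxyphenyl); meso/racemic mixture), via 2,4,6-trimethoxyphenyllithium 7 (not isolated)
Conditions: 1 (2.4 equiv), n-BuLi, TMEDA, THF, 0 °C to rt; then 6, −78 °C to rt; H2O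
Reagents that add atoms: n-butyllithium, [Li]CCCC (supplies only the lithium of intermediate 7)
Why: Directed ortho-lithiation of 1 between two methoxy groups gives aryllithium 7, which adds 1,2 to both non-enolisable aldehyde groups of 6; the two carbinol centres form without control, which does not matter because both become CH2 in step 4.

Step 4
Reactants: 8 bis-carbinol
Product: 9 linear tetraarene (four trimethoxybenzene rings joined by three CH2 bridges; 2,4,6-trimethoxybenzyl ends, 1,3-linked inner rings)
Conditions: Et3SiH, CF3CO2H, CH2Cl2, 0 °C
Reagents that add atoms: none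
Why: Twofold ionic hydrogenation: each carbinol ionises to a strongly stabilised diarylmethyl cation far faster than any ring is ipso-protonated, and the excess silane delivers hydride to the cations at once, so low temperature and short contact should spare the bridges.

Step 5
Reactants: 9 linear tetraarene; 10 butyric acid
Product: 12 tetrabutyryl dodecamethyl ether (9 with one butyryl group on the free carbon of rings B and C and on one free carbon of rings A and D), via butyric trifluoroacetic anhydride 11 (not isolated)
Conditions: 10 (6 equiv), (CF3CO)2O (5 equiv), CH2Cl2, 0 °C, 30 min; then 9, 0 °C to rt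
Reagents that add atoms: trifluoroacetic anhydride, O=C(OC(=O)C(F)(F)F)C(F)(F)F (supplies only the CF3CO2 part of intermediate 11)
Why: Mixed anhydride 11 acts as a butyryl cation donor that attacks, on each ring, the C–H carbon flanked by two methoxy-bearing carbons, and loss of the proton to trifluoroacetate restores the arene, so four aryl–C(=O) bonds form in one operation. The closest known reaction type is the Friedel–Crafts acylation of 1,3,5-trimethoxyarenes with a carboxylic acid and (CF3CO)2O. No ring is closed and no stereocentre is formed. One acyl group per ring is needed: rings B and C have a single free carbon, the two free carbons of rings A and D are equivalent, and the first ketone deactivates its ring against a second acylation, which leaves one C–H on each end ring for the later capping. The CH2 bridges must survive, which the absence of a strong Lewis acid and the low temperature should secure. Keeping butyric acid in excess over the anhydride leaves no free (CF3CO)2O for trifluoroacetylation.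

Step 6
Reactants: 12 tetrabutyryl dodecamethyl ether
Product: 13 tetrabutyryl dodecaphenol (12 with all twelve OCH3 as OH)
Conditions: BBr3 (30 equiv), CH2Cl2, −78 °C to rt; then H2O, 0 °C
Reagents that add atoms: none
Why: Lewis acid ether cleavage: each ArO–CH3 is opened by bromide attack on the methyl group of its borane adduct, the eight methoxy groups ortho to a ketone being helped by chelation, while the acyl groups now deactivate every ring against ipso-protonation at the bridges.

Step 7
Reactants: 13 tetrabutyryl dodecaphenol
Product: 14 bis-Mannich base (13 with CH2N(CH3)2 on the remaining free carbon of rings A and D)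
Conditions: CH2=NMe2+ I− (2.2 equiv), MeCN/THF, 0 °C to rt; aq NaHCO3
Reagents that add atoms: Eschenmoser's salt (N,N-dimethylmethyleneiminium iodide), C=[N+](C)C.[I-]
Why: Mannich aminomethylation with a preformed iminium salt: only rings A and D keep an unsubstituted phenol-activated carbon, so one aminomethyl group should enter at each end, without free formaldehyde that could bridge two chains.

Step 8
Reactants: 15 phloroglucinol; 16 butyryl chloride
Product: 17 1-(2,4,6-trihydroxyphenyl)butan-1-one
Conditions: AlCl3, PhNO2/CH2Cl2, 0 °C to 40 °C; then ice, aq HCl
Reagents that add atoms: none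
Why: Friedel–Crafts acylation of phloroglucinol; the aluminium chelate of the first ketone deactivates the ring, so monoacylation should prevail.

Step 9
Reactants: 17 1-(2,4,6-trihydroxyphenyl)butan-1-one
Product: 18 butyrylfilicinic acid (2-butanoyl-3,5-dihydroxy-4,4-dimethylcyclohexa-2,5-dien-1-one)
Conditions: CH3I (2.1 equiv), NaOMe (3 equiv), MeOH, 0 °C to rt; then aq HCl
Reagents that add atoms: iodomethane, CI
Why: Dearomatising C-methylation of the phenolate: two methyl groups enter the same ring carbon and the resulting gem-dimethyl trione is held as its stabilised vinylogous-acid anion, the known way from acylphloroglucinols to acylfilicinic acids; mono- and over-methylated by-products would be removed by chromatography.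

Step 10
Reactants: 14 bis-Mannich base; 18 butyrylfilicinic acid
Product: 19 target CNP0237140.0
Conditions: 18 (6 equiv), 1,4-dioxane, 80 °C, N2 stream
Reagents that add atoms: none
Why: o-Quinone methide alkylation: thermal loss of dimethylamine from each phenolic Mannich base gives an o-quinone methide on ring A or D, the nucleophilic ring CH of enolised 18 adds in a Michael fashion and tautomerisation restores the arene, with excess 18 and removal of Me2NH driving both ends to completion.

**Compound list**

1 | 1,3,5-trimethoxybenzene | COc1cc(OC)cc(OC)c1 | starting material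
2 | formaldehyde (used as paraformaldehyde) | C=O | starting material
3 | 2,4,6-trimethoxybenzyl alcohol | COc1cc(OC)c(CO)c(OC)c1 | intermediate
4 | bis(2,4,6-trimethoxyphenyl)methane | COc1cc(OC)c(Cc2c(OC)cc(OC)cc2OC)c(OC)c1 | intermediate
5 | bis(iminium) dichloride of the Vilsmeier step | C[N+](C)=Cc1c(OC)cc(OC)c(Cc2c(OC)cc(OC)c(C=[N+](C)C)c2OC)c1OC.[Cl-].[Cl-] | intermediate
6 | 3,3'-methylenebis(2,4,6-trimethoxybenzaldehyde) | O=Cc1c(OC)cc(OC)c(Cc2c(OC)cc(OC)c(C=O)c2OC)c1OC | intermediate
7 | 2,4,6-trimethoxyphenyllithium | [Li]c1c(OC)cc(OC)cc1OC | intermediate
8 | bis-carbinol (meso/racemic mixture, centres not defined) | COc1cc(OC)c(C(O)c2c(OC)cc(OC)c(Cc3c(OC)cc(OC)c(C(O)c4c(OC)cc(OC)cc4OC)c3OC)c2OC)c(OC)c1 | intermediate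
9 | linear tetraarene | COc1cc(OC)c(Cc2c(OC)cc(OC)c(Cc3c(OC)cc(OC)c(Cc4c(OC)cc(OC)cc4OC)c3OC)c2OC)c(OC)c1 | intermediate
10 | butyric acid | CCCC(=O)O | starting material
11 | butyric trifluoroacetic anhydride | CCCC(=O)OC(=O)C(F)(F)F | intermediate
12 | tetrabutyryl dodecamethyl ether | CCCC(=O)c1c(OC)cc(OC)c(Cc2c(OC)c(C(=O)CCC)c(OC)c(Cc3c(OC)c(C(=O)CCC)c(OC)c(Cc4c(OC)cc(OC)c(C(=O)CCC)c4OC)c3OC)c2OC)c1OC | intermediate
13 | tetrabutyryl dodecaphenol | CCCC(=O)c1c(O)cc(O)c(Cc2c(O)c(C(=O)CCC)c(O)c(Cc3c(O)c(C(=O)CCC)c(O)c(Cc4c(O)cc(O)c(C(=O)CCC)c4O)c3O)c2O)c1O | intermediate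
14 | bis-Mannich base | CCCC(=O)c1c(O)c(CN(C)C)c(O)c(Cc2c(O)c(C(=O)CCC)c(O)c(Cc3c(O)c(C(=O)CCC)c(O)c(Cc4c(O)c(CN(C)C)c(O)c(C(=O)CCC)c4O)c3O)c2O)c1O | intermediate
15 | phloroglucinol | Oc1cc(O)cc(O)c1 | starting material
16 | butyryl chloride | CCCC(=O)Cl | starting material
17 | 1-(2,4,6-trihydroxyphenyl)butan-1-one | CCCC(=O)c1c(O)cc(O)cc1O | intermediate
18 | butyrylfilicinic acid | CCCC(=O)C1=C(O)C(C)(C)C(O)=CC1=O | intermediate
19 | target CNP0237140.0 (no stereocentre) | CCCC(=O)C1=C(O)C(C)(C)C(O)=C(Cc2c(O)c(Cc3c(O)c(Cc4c(O)c(Cc5c(O)c(CC6=C(O)C(C)(C)C(O)=C(C(=O)CCC)C6=O)c(O)c(C(=O)CCC)c5O)c(O)c(C(=O)CCC)c4O)c(O)c(C(=O)CCC)c3O)c(O)c(C(=O)CCC)c2O)C1=O | target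

**Step count**

Total: 10 steps. Longest linear sequence: 8 steps (steps 1 to 7 and step 10); steps 8 and 9 form the side branch to 18.

**Steps most likely to fail**

Step 5. The trifluoroacetic acid set free may protonate or acylate the electron-rich rings at the bridge-bearing carbons and so break the chain, and the crowded positions of rings B and C may be acylated incompletely. The fallback sets out from 9 and avoids protic acid. POCl3/DMF, as in step 2, should formylate each ring once; the tetra(iminium) tetrachloride F1 is hydrolysed with aqueous NaOH to the tetraaldehyde F2. n-PrMgBr in THF at 0 °C should then give the tetracarbinol F3 as a diastereomer mixture. Oxidation of its four benzylic alcohols with Dess–Martin periodinane and NaHCO3 in CH2Cl2 comes back to the route at 12.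

Step 6. Cleavage may stop at the four methoxy groups para to the ketones, which have no chelation help and on rings B and C lie between two CH2 groups. The HBr formed may also open bridges or close xanthene rings between neighbouring phenols. The fallback sets out from 12 and separates the two kinds of ether. BCl3 in CH2Cl2 at 0 °C should remove only the eight chelated ortho-methoxy groups and give the octaphenol tetramethyl ether F4. The four remaining methyl groups are then taken off by thiolate attack on carbon with NaSEt in DMF at 120 °C, without Brønsted acid, which comes back to the route at 13.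

Step 10. Dimethylamine loss may be reversible or slow, the warm amine-containing medium may exchange CH2 bridges by retro-Michael cleavage, and capping may stop after one end. The fallback sets out from 13, leaving out 14, and uses the classical cold condensation. Aqueous formaldehyde (2.2 equiv) and a large excess of 18 in 1% aqueous KOH at 0 °C should hydroxymethylate and couple in one flask. Acidification and removal of the methylenebis(butyrylfilicinic acid) by-product on Sephadex LH-20 come back to the route at 19; this fallback makes no new isolable compound (F0).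

**Further compounds**

F1 | step 5 | tetra(iminium) tetrachloride from fourfold Vilsmeier attack on 9 | C[N+](C)=Cc1c(OC)cc(OC)c(Cc2c(OC)c(C=[N+](C)C)c(OC)c(Cc3c(OC)c(C=[N+](C)C)c(OC)c(Cc4c(OC)cc(OC)c(C=[N+](C)C)c4OC)c3OC)c2OC)c1OC.[Cl-].[Cl-].[Cl-].[Cl-]
F2 | step 5 | tetraaldehyde (9 with one CHO on each ring) | O=Cc1c(OC)cc(OC)c(Cc2c(OC)c(C=O)c(OC)c(Cc3c(OC)c(C=O)c(OC)c(Cc4c(OC)cc(OC)c(C=O)c4OC)c3OC)c2OC)c1OC
F3 | step 5 | tetracarbinol (diastereomer mixture, centres not defined) | CCCC(O)c1c(OC)cc(OC)c(Cc2c(OC)c(C(O)CCC)c(OC)c(Cc3c(OC)c(C(O)CCC)c(OC)c(Cc4c(OC)cc(OC)c(C(O)CCC)c4OC)c3OC)c2OC)c1OC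
F4 | step 6 | octaphenol tetramethyl ether (OCH3 left para to each butyryl group) | CCCC(=O)c1c(O)cc(OC)c(Cc2c(O)c(C(=O)CCC)c(O)c(Cc3c(O)c(C(=O)CCC)c(O)c(Cc4c(OC)cc(O)c(C(=O)CCC)c4O)c3OC)c2OC)c1O
F0 | step 10 | none | none
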